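The amount of G charged stays the same in a closed flask, whether it stands as solid, as dissolved G or as something made from it, so I followed one molecule of G and asked how long that fixed stock could feed Q.

| setting | larch | flask |
|---|---|---|
| G | 20 mM | 20 mM |
| J | 1.3 mM (held) | 1.3 mM (held) |
| remark | the very flask that is asked about, followed so far |  |
| time |  | 5.0 h |

larch run (percent of the G charged): time / h: Q / % = 0.200: 1; 0.667: 4; 1.33: 9; 2.00: 14; 2.50: 18

(standard deviation of a reading: 2 percentage points)

- G is a solid; its amount is given per volume of the solution
- at the start none of J is in solution
- at the start none of G is in solution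

- Wednesday's: doubling the dissolution coefficient of G, all else as stated
- Monday's: doubling the solubility of G, all else as stated
- Saturday's: doubling the transfer coefficient of J, all else as stated
- Tuesday's: doubling the saturation concentration of J, all else as stated

* amount of Q at 5.0 h, in percent of the G charged
* the change that raises the amount of Q at 5.0 h, in percent of the G charged most ("none" if none brings more than 2 percentage points) (Wednesday's / Monday's / Saturday's / Tuesday's / none)
* amount of Q at 5.0 h, in percent of the G charged, after Wednesday's

The larch readings lie close to one line, and from the second reading to the last I read a pace of 1.53 mM h⁻¹, a zero-order pace carrying the scatter of those points. Two times then mattered: the asked 5.0 h and the charge life, the charge divided by the pace of Q, 13.1 h. Every molecule that took another fork would shorten that life, so I held it as an upper bound. Their ratio was 0.382, and the asked time is shorter than the life, so I ran the line on from the last reading and got 37.1%.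

The forecast gave 36%, 37% after Wednesday's, and chose Tuesday's; its ground was: “dissolved G sits at its solubility limit while solid remains”.

The flask gave 34.8%, and 35.9% after Wednesday's, while Tuesday's added 29 percentage points. At 5.00 h this flask still held 12.9% of its G as solid.

    J ⇌ L, rate k1*(csat - [L]) (kL = 0.00700 s⁻¹)
    D + L → Q (k = 0.0460 L mol⁻¹ s⁻¹)
    D → E (k = 2.10 × 10⁻⁵ s⁻¹)
    G ⇌ D, rate k4*(cs4 - [D]) while solid is left; crystals form when [D] > cs4 (solubility = 7.60 mM, k = 0.00200 s⁻¹)
    D + Q → X (k = 5.00 × 10⁻⁴ L mol⁻¹ s⁻¹)
    L → Z (k = 1.10 × 10⁻⁴ s⁻¹)

For the neighbour with 5.0 mM of G, the same pace gives a charge life of 3.27 h, shorter than the asked time, and at 5.00 h that neighbour held 0% of solid G and 54.3% as Q.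

Readings and results come from a simulation with made-up constants; noise was put on by code.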